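**Retrosynthetic overview**
Feature: ring A (C4a, C5, C6, C7, C8, C8a) is a pentasubstituted phloroglucinol whose 3-hydroxy-3-methylbutyl chain on C8 lies between O7 and the ring oxygen O1, so O1, O5 and O7 must be told apart.
Ring C is opened last: C2 comes from DMF dimethyl acetal (O1–C2, C2–C3), the C4–C3 bond from a ring B benzyl Grignard reagent added to a ring A salicylaldehyde, and C4a–C4 from ortho-formylation of a phenol with one free ortho carbon.
Ring A is cut at C8a–C8, C7–C6 and C8a–C4a into 3-(benzyloxy)cyclobutenone and a chain-bearing siloxyalkyne (Danheiser benzannulation); the product has O1 as free hydroxyl, O7 as silyl ether and O5 as benzyl ether.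
Order of rings: ring B is bought (2,4-dihydroxybenzaldehyde), ring A is built by the benzannulation, ring C is closed from the deoxybenzoin; desilylation and hydrogenolysis finish the route.

Key step: step 5

Remark: isoflavone numbering (O1, C2, C3, C4, C4a, C5 to C8, C8a) is used for all ring A intermediates; the target has no stereocentre, and the stereocentres of two intermediates are racemic and disappear later.

**Step 1**
Reactants: 1 hex-5-yn-2-one
Product: 2 2-methylhex-5-yn-2-ol
Conditions: MeMgBr (1.2 equiv), Et2O, −78 → 0 °C; aq NH4Cl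
Reagents that add atoms: methylmagnesium bromide, C[Mg]Br
Why: Grignard 1,2-addition to the methyl ketone is much faster in the cold than deprotonation of the terminal alkyne, so the tertiary carbinol should form cleanly.

**Step 2**
Reactants: 2 2-methylhex-5-yn-2-ol
Product: 3 triethyl[(2-methylhex-5-yn-2-yl)oxy]silane
Conditions: TESOTf, 2,6-lutidine, CH2Cl2, −78 → 0 °C
Reagents that add atoms: triethylsilyl trifluoromethanesulfonate, CC[Si](CC)(CC)OS(=O)(=O)C(F)(F)F
Why: Silylation with a silyl triflate and a hindered pyridine base is the standard way to cap a tertiary alcohol and leaves the terminal alkyne untouched.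

**Step 3**
Reactants: 3 triethyl[(2-methylhex-5-yn-2-yl)oxy]silane
Product: 6 5-methyl-5-(triethylsilyloxy)-1-(triisopropylsilyloxy)hex-1-yne, via lithium acetylide 4 (not isolated), via lithium ynolate 5 (not isolated)
Conditions: n-BuLi, THF, −78 °C; t-BuOOLi (from t-BuOOH + LiN(SiMe3)2, THF, −78 °C), −78 → 0 °C; TIPSOTf, −78 → 0 °C
Reagents that add atoms: lithium tert-butyl peroxide, CC(C)(C)OO[Li] (made from tert-butyl hydroperoxide, CC(C)(C)OO); triisopropylsilyl trifluoromethanesulfonate, CC(C)[Si](C(C)C)(C(C)C)OS(=O)(=O)C(F)(F)F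
Why: Oxidation of a lithium acetylide by the electrophilic oxygen of lithium tert-butyl peroxide gives the lithium ynolate, which the bulky silyl triflate traps on oxygen to give an isolable TIPS siloxyalkyne (acetylide oxidation followed by O-silylation).

**Step 4**
Reactants: 7 3-ethoxycyclobut-2-en-1-one
Product: 8 3-(benzyloxy)cyclobut-2-en-1-one
Conditions: BnOH (2 equiv), PPTS (cat.), toluene, 5 Å MS, 25–40 °C
Reagents that add atoms: benzyl alcohol, OCc1ccccc1
Why: Acid-catalysed transetherification of the vinylogous ester (addition of BnOH at C3 and loss of EtOH) is driven by trapping ethanol on the sieves, and the temperature is held below 40 °C so that the ring does not open to the vinylketene.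

**Step 5**
Reactants: 8 3-(benzyloxy)cyclobut-2-en-1-one; 6 5-methyl-5-(triethylsilyloxy)-1-(triisopropylsilyloxy)hex-1-yne
Product: 13 5-(benzyloxy)-2-[3-methyl-3-(triethylsilyloxy)butyl]-3-(triisopropylsilyloxy)phenol, via benzyloxy vinylketene 9 (not isolated), via vinylcyclobutenone 10 (not isolated), via dienylketene 11 (not isolated), via cyclohexadienone 12 (not isolated)
Conditions: toluene, 80 → 110 °C; 8 added over 3 h to 6 (1.3 equiv)
Reagents that add atoms: none
Why: Thermal 4π electrocyclic opening of 8 gives vinylketene 9, whose electrophilic ketene carbon (future C8a) is attacked by the nucleophilic, chain-bearing carbon of ynol ether 6 in a regioselective [2+2] cycloaddition that gives 10. Reversible 4π opening of 10 gives dienylketene 11, and ring A closes by a thermal disrotatory 6π electrocyclisation (C8a–C4a bond) to dienone 12, which tautomerises to phenol 13. This is the Danheiser benzannulation as known for cyclobutenones and TIPS siloxyalkynes giving resorcinol monosilyl ethers; the 3-alkoxy group on the cyclobutenone is the less common feature. No stereocentre remains, because the one in 10 is lost on ring opening. The step needs one selectivity, the regiochemistry of the ketene–alkyne [2+2], and the polarisation of the ynol ether (the carbon remote from oxygen is nucleophilic) secures it, placing the chain on C8 next to the only free hydroxyl (future O1) and the silyloxy group on C7, with the benzyl ether on C5. Slow addition of 8 to an excess of 6 should keep the vinylketene from acylating the product phenol.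

**Step 6**
Reactants: 13 5-(benzyloxy)-2-[3-methyl-3-(triethylsilyloxy)butyl]-3-(triisopropylsilyloxy)phenol
Product: 15 6-(benzyloxy)-2-hydroxy-3-[3-methyl-3-(triethylsilyloxy)butyl]-4-(triisopropylsilyloxy)benzaldehyde, via hydroxymethylphenol 14 (not isolated)
Conditions: MgCl2, Et3N, (CH2O)n, THF, reflux; aq citric acid
Reagents that add atoms: paraformaldehyde (formaldehyde), C=O
Why: In the magnesium-mediated ortho-formylation (Casnati–Skattebøl reaction) the magnesium phenoxide delivers formaldehyde only to an ortho carbon, C4a being the single free one, and the hydroxymethyl intermediate is oxidised in the flask by hydride transfer to a second formaldehyde.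

**Step 7**
Reactants: 16 2,4-dihydroxybenzaldehyde
Product: 17 2,4-bis(benzyloxy)benzaldehyde
Conditions: BnBr (2.4 equiv), K2CO3, DMF, 70 °C
Reagents that add atoms: benzyl bromide, BrCc1ccccc1
Why: Williamson etherification of both phenols, with heating to alkylate the hydrogen-bonded 2-hydroxyl.

**Step 8**
Reactants: 17 2,4-bis(benzyloxy)benzaldehyde
Product: 18 [2,4-bis(benzyloxy)phenyl]methanol
Conditions: NaBH4, MeOH–THF, 0 °C
Reagents that add atoms: none
Why: Hydride reduction of an aryl aldehyde by NaBH4 is reliable and does not touch benzyl ethers.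

**Step 9**
Reactants: 18 [2,4-bis(benzyloxy)phenyl]methanol
Product: 19 2,4-bis(benzyloxy)-1-(chloromethyl)benzene
Conditions: SOCl2, pyridine, Et2O, 0 °C; used at once
Reagents that add atoms: thionyl chloride, O=S(Cl)Cl
Why: Chlorodehydroxylation of a benzylic alcohol through its chlorosulfite, with pyridine taking up HCl so that the electron-rich benzylic chloride is not ionised.

**Step 10**
Reactants: 19 2,4-bis(benzyloxy)-1-(chloromethyl)benzene; 15 6-(benzyloxy)-2-hydroxy-3-[3-methyl-3-(triethylsilyloxy)butyl]-4-(triisopropylsilyloxy)benzaldehyde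
Product: 21 1-{6-(benzyloxy)-2-hydroxy-3-[3-methyl-3-(triethylsilyloxy)butyl]-4-(triisopropylsilyloxy)phenyl}-2-[2,4-bis(benzyloxy)phenyl]ethan-1-ol (racemic), via benzylic Grignard reagent 20 (not isolated)
Conditions: Mg (activated), THF, 0 °C, slow addition of 19 (dilute); then 15 (0.4 equiv), −78 → 0 °C; aq NH4Cl; crude 21 taken on directly
Reagents that add atoms: none
Why: Grignard formation under cold, dilute conditions limits Wurtz coupling, the first equivalent of 20 deprotonates the phenol and the second adds 1,2 to the aldehyde to form the C4–C3 bond; the new carbinol stereocentre is formed racemic and is removed in step 11.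

**Step 11**
Reactants: 21 1-{6-(benzyloxy)-2-hydroxy-3-[3-methyl-3-(triethylsilyloxy)butyl]-4-(triisopropylsilyloxy)phenyl}-2-[2,4-bis(benzyloxy)phenyl]ethan-1-ol
Product: 22 1-{6-(benzyloxy)-2-hydroxy-3-[3-methyl-3-(triethylsilyloxy)butyl]-4-(triisopropylsilyloxy)phenyl}-2-[2,4-bis(benzyloxy)phenyl]ethan-1-one
Conditions: Dess–Martin periodinane, pyridine, CH2Cl2, 0 °C → rt
Reagents that add atoms: none
Why: Dess–Martin oxidation of the secondary benzylic alcohol under pyridine buffering avoids acid, which would ionise this electron-rich carbinol, and the phenol ends hydrogen-bonded to the new ketone.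

**Step 12**
Reactants: 22 1-{6-(benzyloxy)-2-hydroxy-3-[3-methyl-3-(triethylsilyloxy)butyl]-4-(triisopropylsilyloxy)phenyl}-2-[2,4-bis(benzyloxy)phenyl]ethan-1-one
Product: 24 5-(benzyloxy)-3-[2,4-bis(benzyloxy)phenyl]-8-[3-methyl-3-(triethylsilyloxy)butyl]-7-(triisopropylsilyloxy)-4H-chromen-4-one, via enaminone 23 (not isolated)
Conditions: Me2NCH(OMe)2 (3 equiv), toluene, 90 °C
Reagents that add atoms: N,N-dimethylformamide dimethyl acetal, COC(OC)N(C)C
Why: Condensation of the active methylene with the amide acetal gives the enaminone, and the free C8a hydroxyl then adds to the enamine carbon with loss of dimethylamine (6-endo addition–elimination), the standard deoxybenzoin route to isoflavones, closing ring C at O1–C2.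

**Step 13**
Reactants: 24 5-(benzyloxy)-3-[2,4-bis(benzyloxy)phenyl]-8-[3-methyl-3-(triethylsilyloxy)butyl]-7-(triisopropylsilyloxy)-4H-chromen-4-one
Product: 25 5-(benzyloxy)-3-[2,4-bis(benzyloxy)phenyl]-7-hydroxy-8-(3-hydroxy-3-methylbutyl)-4H-chromen-4-one
Conditions: Bu4NF (3 equiv), THF, 0 °C → rt; aqueous work-up
Reagents that add atoms: none
Why: Fluoride-mediated desilylation should cleave both the aryl TIPS ether and the tertiary TES ether, while the benzyl ethers and the chromone are inert to it.

**Step 14**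
Reactants: 25 5-(benzyloxy)-3-[2,4-bis(benzyloxy)phenyl]-7-hydroxy-8-(3-hydroxy-3-methylbutyl)-4H-chromen-4-one
Product: 26 3-(2,4-dihydroxyphenyl)-5,7-dihydroxy-8-(3-hydroxy-3-methylbutyl)-4H-chromen-4-one (2,3-dehydrokievitone hydrate)
Conditions: H2 (1 atm), Pd/C, EtOAc–MeOH, rt; stopped at the calculated uptake
Reagents that add atoms: none
Why: Catalytic hydrogenolysis removes the three benzyl aryl ethers, and stopping at the calculated hydrogen uptake keeps the C2=C3 bond of the isoflavone from being reduced to the isoflavanone.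

**Compound list**
1 | hex-5-yn-2-one | CC(=O)CCC#C | starting material
2 | 2-methylhex-5-yn-2-ol | CC(C)(O)CCC#C | intermediate
3 | triethyl[(2-methylhex-5-yn-2-yl)oxy]silane | CC[Si](CC)(CC)OC(C)(C)CCC#C | intermediate
4 | [5-methyl-5-(triethylsilyloxy)hex-1-yn-1-yl]lithium | [Li]C#CCCC(C)(C)O[Si](CC)(CC)CC | intermediate
5 | lithium 5-methyl-5-(triethylsilyloxy)hex-1-yn-1-olate | [Li]OC#CCCC(C)(C)O[Si](CC)(CC)CC | intermediate
6 | 5-methyl-5-(triethylsilyloxy)-1-(triisopropylsilyloxy)hex-1-yne | CC(C)(O[Si](CC)(CC)CC)CCC#CO[Si](C(C)C)(C(C)C)C(C)C | intermediate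
7 | 3-ethoxycyclobut-2-en-1-one | CCOC1=CC(=O)C1 | starting material
8 | 3-(benzyloxy)cyclobut-2-en-1-one | O=C1C=C(OCc2ccccc2)C1 | intermediate
9 | 3-(benzyloxy)buta-1,3-dien-1-one | C=C(OCc1ccccc1)C=C=O | intermediate
10 | 4-[1-(benzyloxy)ethenyl]-2-[3-methyl-3-(triethylsilyloxy)butyl]-3-(triisopropylsilyloxy)cyclobut-2-en-1-one (racemic) | O=C1C(CCC(C)(C)O[Si](CC)(CC)CC)=C(O[Si](C(C)C)(C(C)C)C(C)C)C1C(=C)OCc1ccccc1 | intermediate
11 | (3E)-5-(benzyloxy)-2-[3-methyl-3-(triethylsilyloxy)butyl]-3-(triisopropylsilyloxy)hexa-1,3,5-trien-1-one | O=C=C(CCC(C)(C)O[Si](CC)(CC)CC)/C(O[Si](C(C)C)(C(C)C)C(C)C)=C\C(=C)OCc1ccccc1 | intermediate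
12 | 5-(benzyloxy)-2-[3-methyl-3-(triethylsilyloxy)butyl]-3-(triisopropylsilyloxy)cyclohexa-2,4-dien-1-one | O=C1CC(OCc2ccccc2)=CC(O[Si](C(C)C)(C(C)C)C(C)C)=C1CCC(C)(C)O[Si](CC)(CC)CC | intermediate
13 | 5-(benzyloxy)-2-[3-methyl-3-(triethylsilyloxy)butyl]-3-(triisopropylsilyloxy)phenol | CC(C)(O[Si](CC)(CC)CC)CCc1c(O)cc(OCc2ccccc2)cc1O[Si](C(C)C)(C(C)C)C(C)C | intermediate
14 | 3-(benzyloxy)-2-(hydroxymethyl)-6-[3-methyl-3-(triethylsilyloxy)butyl]-5-(triisopropylsilyloxy)phenol | OCc1c(O)c(CCC(C)(C)O[Si](CC)(CC)CC)c(O[Si](C(C)C)(C(C)C)C(C)C)cc1OCc1ccccc1 | intermediate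
15 | 6-(benzyloxy)-2-hydroxy-3-[3-methyl-3-(triethylsilyloxy)butyl]-4-(triisopropylsilyloxy)benzaldehyde | O=Cc1c(O)c(CCC(C)(C)O[Si](CC)(CC)CC)c(O[Si](C(C)C)(C(C)C)C(C)C)cc1OCc1ccccc1 | intermediate
16 | 2,4-dihydroxybenzaldehyde | O=Cc1ccc(O)cc1O | starting material
17 | 2,4-bis(benzyloxy)benzaldehyde | O=Cc1ccc(OCc2ccccc2)cc1OCc1ccccc1 | intermediate
18 | [2,4-bis(benzyloxy)phenyl]methanol | OCc1ccc(OCc2ccccc2)cc1OCc1ccccc1 | intermediate
19 | 2,4-bis(benzyloxy)-1-(chloromethyl)benzene | ClCc1ccc(OCc2ccccc2)cc1OCc1ccccc1 | intermediate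
20 | [2,4-bis(benzyloxy)benzyl]magnesium chloride | Cl[Mg]Cc1ccc(OCc2ccccc2)cc1OCc1ccccc1 | intermediate
21 | 1-{6-(benzyloxy)-2-hydroxy-3-[3-methyl-3-(triethylsilyloxy)butyl]-4-(triisopropylsilyloxy)phenyl}-2-[2,4-bis(benzyloxy)phenyl]ethan-1-ol (racemic) | OC(Cc1ccc(OCc2ccccc2)cc1OCc1ccccc1)c1c(O)c(CCC(C)(C)O[Si](CC)(CC)CC)c(O[Si](C(C)C)(C(C)C)C(C)C)cc1OCc1ccccc1 | intermediate
22 | 1-{6-(benzyloxy)-2-hydroxy-3-[3-methyl-3-(triethylsilyloxy)butyl]-4-(triisopropylsilyloxy)phenyl}-2-[2,4-bis(benzyloxy)phenyl]ethan-1-one | O=C(Cc1ccc(OCc2ccccc2)cc1OCc1ccccc1)c1c(O)c(CCC(C)(C)O[Si](CC)(CC)CC)c(O[Si](C(C)C)(C(C)C)C(C)C)cc1OCc1ccccc1 | intermediate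
23 | 1-{6-(benzyloxy)-2-hydroxy-3-[3-methyl-3-(triethylsilyloxy)butyl]-4-(triisopropylsilyloxy)phenyl}-2-[2,4-bis(benzyloxy)phenyl]-3-(dimethylamino)prop-2-en-1-one (alkene geometry not defined) | CN(C)C=C(c1ccc(OCc2ccccc2)cc1OCc1ccccc1)C(=O)c1c(O)c(CCC(C)(C)O[Si](CC)(CC)CC)c(O[Si](C(C)C)(C(C)C)C(C)C)cc1OCc1ccccc1 | intermediate
24 | 5-(benzyloxy)-3-[2,4-bis(benzyloxy)phenyl]-8-[3-methyl-3-(triethylsilyloxy)butyl]-7-(triisopropylsilyloxy)-4H-chromen-4-one | CC[Si](CC)(CC)OC(C)(C)CCc1c(O[Si](C(C)C)(C(C)C)C(C)C)cc(OCc2ccccc2)c2c(=O)c(-c3ccc(OCc4ccccc4)cc3OCc3ccccc3)coc12 | intermediate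
25 | 5-(benzyloxy)-3-[2,4-bis(benzyloxy)phenyl]-7-hydroxy-8-(3-hydroxy-3-methylbutyl)-4H-chromen-4-one | CC(C)(O)CCc1c(O)cc(OCc2ccccc2)c2c(=O)c(-c3ccc(OCc4ccccc4)cc3OCc3ccccc3)coc12 | intermediate
26 | 3-(2,4-dihydroxyphenyl)-5,7-dihydroxy-8-(3-hydroxy-3-methylbutyl)-4H-chromen-4-one (2,3-dehydrokievitone hydrate) | CC(C)(O)CCc1c(O)cc(O)c2c(=O)c(-c3ccc(O)cc3O)coc12 | target

**Totals**
Total step count: 14.
Longest linear sequence: 10 steps (steps 1, 2, 3, 5, 6, 10, 11, 12, 13, 14).

**Steps most likely to fail**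

1. Step 5 (benzannulation). The vinylogous-ester stabilisation of 8 may make ring opening slow, so that self-condensation of 8, thermal rearrangement of 6 and acylation of the new phenol by the vinylketene outpace the [2+2] capture. The fallback sets out from 6 and comes back at 10, and through it at 13. It makes the same vinylketene 9 at or below room temperature from an open-chain acid chloride, so that ketene formation no longer depends on ring opening. Ethyl but-2-ynoate and benzyl alcohol (PMe3 cat., CH2Cl2) should give, by conjugate addition, ethyl (E)-3-(benzyloxy)but-2-enoate F1. LiOH (THF–H2O) should then give (E)-3-(benzyloxy)but-2-enoic acid F2, and 1-chloro-N,N,2-trimethylprop-1-en-1-amine (CH2Cl2, 0 °C) should convert it under neutral conditions into (E)-3-(benzyloxy)but-2-enoyl chloride F3. Slow addition of Et3N to F3 and 6 (toluene, 0 °C to rt) should effect 1,4-dehydrochlorination to 9, which 6 captures as 10. The filtered solution is then heated at 80–110 °C to take 10 through 11 and 12 to 13.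

2. Step 10 (benzylic Grignard addition). Homocoupling during magnesium insertion and ionisation of the electron-rich benzylic chloride may deplete the organomagnesium reagent, so that the addition stalls at the magnesium phenoxide of the aldehyde. The fallback sets out from 15 and comes back at 24. It brings ring B in by cross-coupling instead. MeMgBr (THF, −78 °C) should add to 15 to give the ring A 1-arylethanol F4, and Dess–Martin oxidation should give the 2-hydroxyacetophenone F5. DMF dimethyl acetal (toluene, 90 °C) should give the enaminone F6, and I2 (CHCl3, rt) should close ring C with loss of dimethylamine to give the 3-iodochromone F7. Suzuki–Miyaura coupling of F7 with commercial 2,4-bis(benzyloxy)phenylboronic acid (Pd(PPh3)4, K2CO3, dioxane–H2O, 80 °C) should form the C3–aryl bond and give 24.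

3. Step 4 (transetherification). The acid needed for exchange may also hydrolyse or open the strained ring, and the exchange equilibrium may not be driven to completion. The fallback sets out from 7 and comes back at 8. Dilute aqueous HCl (0 °C) should hydrolyse 7 to cyclobutane-1,3-dione F8. This strongly acidic enol is then O-benzylated under Mitsunobu conditions (BnOH, PPh3, diisopropyl azodicarboxylate, THF, 0 °C) to give 8 without acid or heat.

**Further compounds**
F1 | step 5 | ethyl (E)-3-(benzyloxy)but-2-enoate | CCOC(=O)/C=C(\C)OCc1ccccc1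
F2 | step 5 | (E)-3-(benzyloxy)but-2-enoic acid | OC(=O)/C=C(\C)OCc1ccccc1
F3 | step 5 | (E)-3-(benzyloxy)but-2-enoyl chloride | ClC(=O)/C=C(\C)OCc1ccccc1
F4 | step 10 | 1-{6-(benzyloxy)-2-hydroxy-3-[3-methyl-3-(triethylsilyloxy)butyl]-4-(triisopropylsilyloxy)phenyl}ethan-1-ol (racemic) | CC(O)c1c(O)c(CCC(C)(C)O[Si](CC)(CC)CC)c(O[Si](C(C)C)(C(C)C)C(C)C)cc1OCc1ccccc1
F5 | step 10 | 1-{6-(benzyloxy)-2-hydroxy-3-[3-methyl-3-(triethylsilyloxy)butyl]-4-(triisopropylsilyloxy)phenyl}ethan-1-one | CC(=O)c1c(O)c(CCC(C)(C)O[Si](CC)(CC)CC)c(O[Si](C(C)C)(C(C)C)C(C)C)cc1OCc1ccccc1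
F6 | step 10 | (E)-1-{6-(benzyloxy)-2-hydroxy-3-[3-methyl-3-(triethylsilyloxy)butyl]-4-(triisopropylsilyloxy)phenyl}-3-(dimethylamino)prop-2-en-1-one | CN(C)/C=C/C(=O)c1c(O)c(CCC(C)(C)O[Si](CC)(CC)CC)c(O[Si](C(C)C)(C(C)C)C(C)C)cc1OCc1ccccc1
F7 | step 10 | 5-(benzyloxy)-3-iodo-8-[3-methyl-3-(triethylsilyloxy)butyl]-7-(triisopropylsilyloxy)-4H-chromen-4-one | CC[Si](CC)(CC)OC(C)(C)CCc1c(O[Si](C(C)C)(C(C)C)C(C)C)cc(OCc2ccccc2)c2c(=O)c(I)coc12
F8 | step 4 | cyclobutane-1,3-dione | O=C1CC(=O)C1
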